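**Retrosynthetic overview**
- The C3 ester is formed last by Mitsunobu inversion of a 3β-alcohol with (2E,4R)-4-(angeloyloxy)hex-2-enoic acid (from (R)-pent-1-en-3-ol by angeloylation and cross-metathesis with acrylic acid), followed by desilylation.
- The decalin core is made in one flask from two acyclic partners: a catalytic enantioselective [4+2] closes ring B (C4–C5, C1–C10), then a SmI2 ketyl–nitrile cyclisation closes ring A (C8–C9) and delivers the C8 ketone and C9 alcohol directly.
- The (Z)-enal nitrile comes from 4-methylfuran-2(5H)-one (fixes the Z alkene; C5, C6, C9, C10, C14) and 3-methylbut-3-enenitrile (C7, C8, isopropenyl); the diene comes from ethyl vinyl ketone (C1–C4, C15).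
- Ring order: ring B first, ring A second, both in the key step.

Assumption: ring compounds carry eremophilane numbering (decalin C1–C10, methyls on C4 and C5, isopropenyl on C7; β = face of the C5 methyl), and (3R)-pent-1-en-3-ol and 4-methylfuran-2(5H)-one are bought.

Step 1
Reactants: 1 4-methylfuran-2(5H)-one
Product: 2 (2Z)-4-hydroxy-N-methoxy-N,3-dimethylbut-2-enamide
Conditions: Me(MeO)NH·HCl, AlMe3, CH2Cl2, 0 → 23 °C
Reagents that add atoms: N,O-dimethylhydroxylamine hydrochloride, CNOC.Cl
Why: Weinreb aminolysis of the lactone by the aluminium amide opens the acyl C–O bond and keeps the ring-derived Z geometry of the trisubstituted alkene.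

Step 2
Reactants: 2 (2Z)-4-hydroxy-N-methoxy-N,3-dimethylbut-2-enamide
Product: 3 (2Z)-4-bromo-N-methoxy-N,3-dimethylbut-2-enamide
Conditions: CBr4, PPh3, CH2Cl2, 0 °C, used crude
Reagents that add atoms: carbon tetrabromide, BrC(Br)(Br)Br
Why: The Appel reaction converts the primary allylic alcohol into the bromide under neutral conditions at 0 °C, so the Z alkene is untouched.

Step 3
Reactants: 3 (2Z)-4-bromo-N-methoxy-N,3-dimethylbut-2-enamide; 4 3-methylbut-3-enenitrile
Product: 5 (2Z)-5-cyano-N-methoxy-N,3,6-trimethylhepta-2,6-dienamide (racemic at C5)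
Conditions: 4 (1.5 equiv), LDA, THF, −78 °C; then 3, −78 → −40 °C
Reagents that add atoms: none
Why: SN2 alkylation of the lithiated allyl cyanide at its α-carbon by the primary allylic bromide forms C6–C7; the new centre (later C7) is racemic and is set later by equilibration next to the C8 ketone.

Step 4
Reactants: 5 (2Z)-5-cyano-N-methoxy-N,3,6-trimethylhepta-2,6-dienamide
Product: 6 (4Z)-4-methyl-6-oxo-2-(prop-1-en-2-yl)hex-4-enenitrile (racemic at C2)
Conditions: DIBAL-H (1.05 equiv), THF, −78 °C, 20 min; Rochelle salt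
Reagents that add atoms: none
Why: DIBAL-H reduction of the Weinreb amide stops at the chelated aluminate and releases the Z enal on work-up, while the slower-reacting nitrile survives at −78 °C.

Step 5
Reactants: 7 pent-1-en-3-one
Product: 8 tert-butyldimethyl[(3Z)-penta-1,3-dien-3-yloxy]silane
Conditions: TBSOTf, Et3N, Et2O, 0 °C
Reagents that add atoms: tert-butyldimethylsilyl triflate, CC(C)(C)[Si](C)(C)OS(=O)(=O)C(F)(F)F
Why: Soft enolisation and O-silylation (silyl enol ether formation) of the ethyl ketone gives the Z dienol ether, whose terminal methyl sits outside and can enter a cycloaddition.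

Step 6
Reactants: 6 (4Z)-4-methyl-6-oxo-2-(prop-1-en-2-yl)hex-4-enenitrile; 8 tert-butyldimethyl[(3Z)-penta-1,3-dien-3-yloxy]silane
Product: 11 9β-hydroxy-4β,5β-dimethyl-7β-isopropenyl-10βH-eremophil-11-ene-3,8-dione, via cycloadduct aldehyde 9 (not isolated), via silyl enol ether ketol 10 (not isolated)
Conditions: 8 (1.8 equiv), o-tolyl-oxazaborolidinium triflimide (20 mol %, whichever enantiomer gives the drawn configuration of 9), PhMe, −40 → −20 °C; then THF (0.01 M), t-BuOH, HMPA, SmI2 (2.5 equiv), −78 → 0 °C; then 1 M HCl, 23 °C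
Reagents that add atoms: water, O
Why: Proposed new method: the cationic oxazaborolidine binds the Z enal (B–O coordination plus formyl C–H···O contact) and shields one face, so the silyloxydiene adds in a suprafacial endo [4+2] with its methyl-bearing nucleophilic terminus at the β-carbon, which sets the C5 quaternary centre, C10 and the absolute configuration with C6 and C9 cis as dictated by the Z alkene (the catalyst enantiomer that exposes the Si face at C10 is assigned from the configuration of the first sample of 11); SmI2/HMPA then converts the aldehyde into a ketyl that closes ring A by 6-exo-dig addition to the nitrile through a chair with the O–Sm group equatorial (9β), the imine hydrolyses to the C8 ketone, and the acid stage cleaves the silyl enol ether and equilibrates the enolisable centres C4 and C7 to the all-equatorial cis-decalin; the closest known reaction types are the oxazaborolidinium-catalysed Diels–Alder reaction of enals with 2-silyloxydienes, the mixed-Lewis-acid Diels–Alder reaction of hindered silyloxydienes and the SmI2 ketyl–nitrile reductive cyclisation to α-hydroxy ketones.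

Step 7
Reactants: 11 9β-hydroxy-4β,5β-dimethyl-7β-isopropenyl-10βH-eremophil-11-ene-3,8-dione
Product: 12 9β-(triethylsilyloxy)-4β,5β-dimethyl-7β-isopropenyl-10βH-eremophil-11-ene-3,8-dione
Conditions: TESOTf, 2,6-lutidine, CH2Cl2, −78 °C
Reagents that add atoms: triethylsilyl triflate, CC[Si](CC)(CC)OS(=O)(=O)C(F)(F)F
Why: Silyl ether formation masks the only hydroxyl so that the hydride and Mitsunobu steps act at C3 alone; no stereocentre is touched.

Step 8
Reactants: 12 9β-(triethylsilyloxy)-4β,5β-dimethyl-7β-isopropenyl-10βH-eremophil-11-ene-3,8-dione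
Product: 13 3β-hydroxy-9β-(triethylsilyloxy)-4β,5β-dimethyl-7β-isopropenyl-10βH-eremophil-11-en-8-one
Conditions: L-Selectride (1.1 equiv), THF, −78 °C; then H2O
Reagents that add atoms: none
Why: In this bulky-hydride ketone reduction L-Selectride attacks C3 along the equatorial trajectory, away from the axial C5 methyl, giving the axial 3β-alcohol, while the C8 ketone flanked by C7-isopropenyl and C9-OTES is too hindered to react at −78 °C.

Step 9
Reactants: 14 (3R)-pent-1-en-3-ol; 15 angelic acid [(2Z)-2-methylbut-2-enoic acid]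
Product: 16 (3R)-pent-1-en-3-yl (2Z)-2-methylbut-2-enoate
Conditions: 15, 2,4,6-Cl3C6H2COCl, Et3N, PhMe, 23 °C; then 14, 80 °C (no DMAP)
Reagents that add atoms: none
Why: Yamaguchi esterification through the mixed anhydride acylates the alcohol with retention at the carbinol carbon and, without DMAP, avoids angelate-to-tiglate isomerisation.

Step 10
Reactants: 16 (3R)-pent-1-en-3-yl (2Z)-2-methylbut-2-enoate; 17 acrylic acid
Product: 18 (2E,4R)-4-{[(2Z)-2-methylbut-2-enoyl]oxy}hex-2-enoic acid
Conditions: 17 (4 equiv), Hoveyda–Grubbs II (5 mol %), CH2Cl2, 40 °C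
Reagents that add atoms: none
Why: Olefin cross-metathesis joins the terminal vinyl group to acrylic acid with E selectivity; the trisubstituted electron-poor angelate alkene is inert and the stereocentre is not involved.

Step 11
Reactants: 13 3β-hydroxy-9β-(triethylsilyloxy)-4β,5β-dimethyl-7β-isopropenyl-10βH-eremophil-11-en-8-one; 18 (2E,4R)-4-{[(2Z)-2-methylbut-2-enoyl]oxy}hex-2-enoic acid
Product: 19 3α-{[(2E,4R)-4-(angeloyloxy)hex-2-enoyl]oxy}-9β-(triethylsilyloxy)-4β,5β-dimethyl-7β-isopropenyl-10βH-eremophil-11-en-8-one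
Conditions: PPh3, DIAD, PhMe, 0 → 23 °C
Reagents that add atoms: none
Why: In the Mitsunobu esterification the carboxylate displaces the axial 3β-oxyphosphonium by SN2 with inversion, giving the equatorial 3α-ester.

Step 12
Reactants: 19 3α-{[(2E,4R)-4-(angeloyloxy)hex-2-enoyl]oxy}-9β-(triethylsilyloxy)-4β,5β-dimethyl-7β-isopropenyl-10βH-eremophil-11-en-8-one
Product: 20 CNP0190706.1, (3R,4R,5R,7R,9R,10S)-3α-{[(2E,4R)-4-(angeloyloxy)hex-2-enoyl]oxy}-9β-hydroxy-10βH-eremophil-11-en-8-one
Conditions: HF·pyridine, THF, 0 °C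
Reagents that add atoms: none
Why: Fluoride-mediated desilylation removes the TES ether without affecting the two esters, the isopropenyl group or the α-ketol.

**Compound list**
1 | 4-methylfuran-2(5H)-one | CC1=CC(=O)OC1 | starting material
2 | (2Z)-4-hydroxy-N-methoxy-N,3-dimethylbut-2-enamide | CON(C)C(=O)/C=C(/C)CO | intermediate
3 | (2Z)-4-bromo-N-methoxy-N,3-dimethylbut-2-enamide | CON(C)C(=O)/C=C(/C)CBr | intermediate
4 | 3-methylbut-3-enenitrile | C=C(C)CC#N | starting material
5 | (2Z)-5-cyano-N-methoxy-N,3,6-trimethylhepta-2,6-dienamide, racemic at C5 | CON(C)C(=O)/C=C(/C)CC(C#N)C(C)=C | intermediate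
6 | (4Z)-4-methyl-6-oxo-2-(prop-1-en-2-yl)hex-4-enenitrile, racemic at C2 | O=C/C=C(/C)CC(C#N)C(C)=C | intermediate
7 | pent-1-en-3-one | C=CC(=O)CC | starting material
8 | tert-butyldimethyl[(3Z)-penta-1,3-dien-3-yloxy]silane | C=C/C(O[Si](C)(C)C(C)(C)C)=C/C | intermediate
9 | (1S,5S,6R)-4-[(tert-butyldimethylsilyl)oxy]-6-(2-cyano-3-methylbut-3-en-1-yl)-5,6-dimethylcyclohex-3-ene-1-carbaldehyde; endo adduct with CHO, cyanoalkyl arm and C5 methyl all cis; both epimers at the nitrile carbon; not isolated | O=C[C@H]1CC=C(O[Si](C)(C)C(C)(C)C)[C@@H](C)[C@@]1(C)CC(C#N)C(C)=C | intermediate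
10 | 3-[(tert-butyldimethylsilyl)oxy]-9β-hydroxy-4α,5β-dimethyl-7-isopropenyl-10βH-eremophila-2,11-dien-8-one; 4-epi, both C7 epimers; not isolated | C=C(C)C1C[C@@]2(C)[C@H](CC=C(O[Si](C)(C)C(C)(C)C)[C@H]2C)[C@@H](O)C1=O | intermediate
11 | 9β-hydroxy-4β,5β-dimethyl-7β-isopropenyl-10βH-eremophil-11-ene-3,8-dione | C=C(C)[C@H]1C[C@@]2(C)[C@H](CCC(=O)[C@@H]2C)[C@@H](O)C1=O | intermediate
12 | 9β-(triethylsilyloxy)-4β,5β-dimethyl-7β-isopropenyl-10βH-eremophil-11-ene-3,8-dione | C=C(C)[C@H]1C[C@@]2(C)[C@H](CCC(=O)[C@@H]2C)[C@@H](O[Si](CC)(CC)CC)C1=O | intermediate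
13 | 3β-hydroxy-9β-(triethylsilyloxy)-4β,5β-dimethyl-7β-isopropenyl-10βH-eremophil-11-en-8-one | C=C(C)[C@H]1C[C@@]2(C)[C@H](CC[C@H](O)[C@@H]2C)[C@@H](O[Si](CC)(CC)CC)C1=O | intermediate
14 | (3R)-pent-1-en-3-ol | C=C[C@H](O)CC | starting material
15 | angelic acid, (2Z)-2-methylbut-2-enoic acid | C/C=C(/C)C(=O)O | starting material
16 | (3R)-pent-1-en-3-yl (2Z)-2-methylbut-2-enoate | C=C[C@@H](CC)OC(=O)/C(C)=C\C | intermediate
17 | acrylic acid | C=CC(=O)O | starting material
18 | (2E,4R)-4-{[(2Z)-2-methylbut-2-enoyl]oxy}hex-2-enoic acid | OC(=O)/C=C/[C@@H](CC)OC(=O)/C(C)=C\C | intermediate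
19 | 3α-{[(2E,4R)-4-(angeloyloxy)hex-2-enoyl]oxy}-9β-(triethylsilyloxy)-4β,5β-dimethyl-7β-isopropenyl-10βH-eremophil-11-en-8-one | C=C(C)[C@H]1C[C@@]2(C)[C@H](CC[C@@H](OC(=O)/C=C/[C@@H](CC)OC(=O)/C(C)=C\C)[C@@H]2C)[C@@H](O[Si](CC)(CC)CC)C1=O | intermediate
20 | CNP0190706.1, (3R,4R,5R,7R,9R,10S)-3α-{[(2E,4R)-4-(angeloyloxy)hex-2-enoyl]oxy}-9β-hydroxy-10βH-eremophil-11-en-8-one | C=C(C)[C@H]1C[C@@]2(C)[C@H](CC[C@@H](OC(=O)/C=C/[C@@H](CC)OC(=O)/C(C)=C\C)[C@@H]2C)[C@@H](O)C1=O | target

**Step count:** 12 steps in total; longest linear sequence 9 steps (steps 1–4, 6–8, 11, 12).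

**Three steps most likely to fail**

Step 6 is the most exposed. The hindered cycloaddition may lose to 1,2-addition at the aldehyde or give low ee, and the aldehyde ketyl may dimerise or be reduced instead of cyclising. The fallback separates the two ring closures and takes the absolute configuration from resolution instead of catalysis; it sets out from 6 and 8 and comes back at 11. Compounds 6 and 8 are combined under the achiral mixed Lewis acid AlBr3/AlMe3 (or at 12 kbar), and the racemic cycloadduct is isolated, that is 9 together with its mirror image ent-cycloadduct F1. A separate titanium(III)-catalysed ketyl–nitrile coupling (Cp2TiCl2, Zn, Me3SiCl, Et3N·HCl) closes ring A to 10 and its mirror image ent-ketol F2. Acid hydrolysis and equilibration give racemic 11, that is 11 plus its mirror image ent-dione F3, and preparative chiral SFC delivers 11.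

Step 11 may give elimination to the C2–C3 alkene or no reaction, because the axial alcohol is hindered by the C4 methyl. The fallback avoids inversion altogether; it sets out from 12 and comes back at 19. A ketoreductase chosen from a panel for hydride delivery to the hindered face (NADPH recycled with isopropanol) reduces 12 directly to the equatorial 3α-alcohol F4. F4 is then acylated with retention by the Yamaguchi mixed anhydride of 18 to give 19.

Step 3 depends on the (Z)-γ-bromo amide 3, which can relactonise or lose its geometry before it is alkylated. The fallback builds the Z alkene by carbometalation instead; it sets out from 4 and comes back at 5. Lithiated 4 is alkylated with methyl 4-bromobut-2-ynoate to methyl 5-cyano-6-methylhept-6-en-2-ynoate F5. Syn-carbocupration with Me2CuLi at −78 °C and protonation give methyl (2Z)-5-cyano-3,6-dimethylhepta-2,6-dienoate F6 with the ester and the cyanoalkyl arm cis. Aminolysis with Me(MeO)NH·HCl and i-PrMgCl then gives 5.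

**Further compounds**
F1 | step 6 | mirror image of cycloadduct 9, (1R,5R,6S)-4-[(tert-butyldimethylsilyl)oxy]-6-(2-cyano-3-methylbut-3-en-1-yl)-5,6-dimethylcyclohex-3-ene-1-carbaldehyde | O=C[C@@H]1CC=C(O[Si](C)(C)C(C)(C)C)[C@H](C)[C@]1(C)CC(C#N)C(C)=C
F2 | step 6 | mirror image of ketol 10 | C=C(C)C1C[C@]2(C)[C@@H](CC=C(O[Si](C)(C)C(C)(C)C)[C@@H]2C)[C@H](O)C1=O
F3 | step 6 | mirror image of dione 11 | C=C(C)[C@@H]1C[C@]2(C)[C@@H](CCC(=O)[C@H]2C)[C@H](O)C1=O
F4 | step 11 | 3α-hydroxy-9β-(triethylsilyloxy)-4β,5β-dimethyl-7β-isopropenyl-10βH-eremophil-11-en-8-one | C=C(C)[C@H]1C[C@@]2(C)[C@H](CC[C@@H](O)[C@@H]2C)[C@@H](O[Si](CC)(CC)CC)C1=O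
F5 | step 3 | methyl 5-cyano-6-methylhept-6-en-2-ynoate | COC(=O)C#CCC(C#N)C(C)=C
F6 | step 3 | methyl (2Z)-5-cyano-3,6-dimethylhepta-2,6-dienoate | COC(=O)/C=C(/C)CC(C#N)C(C)=C
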